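**Assumptions (one line each)**
- Ring numbering used here is defined from the target SMILES: C1 = CH2 between C10 and C2; C2 = CH(OH); C3 = CH2; C4 = C(OH)(CH3); C5 = CH(OiBu); C6 = CH–O(lactone); C7 = lactone β-CH; C8 = CH(OiBu); C9 = C=O; C10 = CH(CH3); C11/C12/C13 = lactone α-C / C=O / exocyclic CH2. Target = (2S,4S,5S,6R,7R,8S,10S).
- (S)-β-Methyl-γ-butyrolactone is taken as purchasable in enantiopure form; the target is treated as the open keto-alcohol drawn (it may equilibrate with a C2-O/C9 hemiketal).

**Retrosynthetic overview**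
1. The 10-membered ring and the α-methylene lactone are formed together, last, by a radical addition–fragmentation macrocyclization that makes C7–C8: a C8 α-(isobutyryloxy)alkyl radical adds to C7 of a γ-substituted α-(sulfonylmethyl)butenolide and expels the sulfonyl radical (sets C7 and C8).
2. The seco-aldehyde comes from a chelation-controlled Mukaiyama aldol (C3–C4, sets C4) and a 1,3-syn reduction (sets C2), joining an East enol silane (C1–C3, C8–C10) to a West keto-butenolide (C4–C7, C11–C13).
3. West: vinylogous Mukaiyama aldol of a sulfonylmethyl silyloxyfuran (from tulipalin A) with methylglyoxal (sets C5, C6); the lactone ring is therefore present from the start.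
4. East: (S)-β-methyl-γ-butyrolactone supplies C10; a temporary C9 carbinol stereocentre is installed to relay configuration to C8 and is later oxidised to the ketone.

**Route**

Step 1
Reactants: 1, (S)-4-methyldihydrofuran-2(3H)-one
Product: 2, (S)-5-hydroxy-4-methylpentan-2-one (in equilibrium with its cyclic hemiketal)
Conditions: MeLi (1.05 equiv), THF, −78 °C; NH4Cl
Reagents that add atoms: methyllithium, [Li]C
Why: Mono-addition of MeLi to a lactone stops at the tetrahedral alkoxide at −78 °C and gives the methyl ketone on work-up; C10 is untouched.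

Step 2
Reactants: 2
Product: 3, (S)-2-methyl-4-oxopentanal
Conditions: Dess–Martin periodinane, NaHCO3, CH2Cl2, 0 °C; used crude
Reagents that add atoms: none
Why: Buffered Dess–Martin oxidation of the primary alcohol (open form) gives the aldehyde without epimerising the α-stereocentre.

Step 3
Reactants: 3
Product: 4, (4S,5R)-5-hydroxy-4-methylhept-6-en-2-one
Conditions: salt-free (CH2=CH)2Zn, (+)-MIB (10 mol %; antipode chosen for Re-face delivery), toluene, −20 °C
Reagents that add atoms: divinylzinc, C=C[Zn]C=C
Why: Amino-alcohol-catalysed organozinc addition is selective for the aldehyde over the ketone, and catalyst control overrides the weak Felkin bias to give the 4,5-anti carbinol (future C9, a temporary stereocentre).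

Step 4
Reactants: 4
Product: 5, (4S,5R)-5-(tert-butyldimethylsilyloxy)-4-methylhept-6-en-2-one
Conditions: TBSCl, imidazole, DMF, rt
Reagents that add atoms: TBSCl, CC(C)(C)[Si](C)(C)Cl
Why: Standard silylation of the open-chain secondary alcohol; TBS survives all steps up to step 16.

Step 5
Reactants: 5
Product: 6, (3R,4S)-3-(tert-butyldimethylsilyloxy)-4-methyl-6-(trimethylsilyloxy)hepta-1,6-diene
Conditions: LDA, THF, −78 °C; TMSCl, Et3N; non-aqueous work-up, used directly
Reagents that add atoms: TMSCl, C[Si](C)(C)Cl
Why: Kinetic deprotonation of the methyl ketone at CH3 and O-silylation give the terminal enol silane (C3 nucleophile).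

Step 6
Reactants: 7, α-methylene-γ-butyrolactone (tulipalin A)
Product: 8, 3-(bromomethyl)furan-2(5H)-one
Conditions: Br2, CH2Cl2, 0 °C; then Et3N, 0 °C → rt
Reagents that add atoms: bromine, BrBr
Why: Bromine addition followed by E2 loss of HBr from the tertiary α-bromide gives the conjugated butenolide bearing CH2Br.

Step 7
Reactants: 8
Product: 9, 3-[(ethylsulfonyl)methyl]furan-2(5H)-one
Conditions: EtSO2Na, DMF, rt
Reagents that add atoms: sodium ethanesulfinate, CCS(=O)[O-].[Na+]
Why: S-alkylation of the sulfinate by the allylic bromide; any SN2′ product is reversible and funnels to the conjugated allyl sulfone.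

Step 8
Reactants: 9
Product: 10, 3-[(ethylsulfonyl)methyl]-2-(trimethylsilyloxy)furan
Conditions: TMSOTf, Et3N, CH2Cl2, 0 °C; used crude
Reagents that add atoms: TMSOTf, C[Si](C)(C)OS(=O)(=O)C(F)(F)F
Why: Soft enolisation at the γ-CH2 (the most acidic site) gives the aromatic 2-silyloxyfuran.

Step 9
Reactants: 10; 11, methylglyoxal (anhydrous, freshly distilled)
Product: 12, (R)-3-[(ethylsulfonyl)methyl]-5-[(S)-1-hydroxy-2-oxopropyl]furan-2(5H)-one
Conditions: Cu(OTf)2/(S,S)-t-Bu-box (10 mol %; ligand antipode selected to give 5R), CH2Cl2, −78 °C; 1 M HCl work-up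
Reagents that add atoms: none
Why: Catalytic asymmetric vinylogous Mukaiyama aldol at the aldehyde of the Cu-chelated 1,2-dicarbonyl; γ-attack through an open transition state gives the threo adduct, setting C6 (R) and C5 (S).

Step 10
Reactants: 12; 6 (1.5 equiv)
Product: 13, (R)-5-[(1S,2S,6S,7R)-7-(tert-butyldimethylsilyloxy)-1,2-dihydroxy-2,6-dimethyl-4-oxonon-8-en-1-yl]-3-[(ethylsulfonyl)methyl]furan-2(5H)-one
Conditions: Me2AlCl (2.2 equiv) added to 12, CH2Cl2, −78 °C (CH4 evolution); then 6, −78 → −40 °C; Rochelle salt / dilute HCl work-up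
Reagents that add atoms: none
Why: Chelation-controlled Mukaiyama aldol: the aluminium alkoxide of C5–OH chelates the C4 ketone, and the enol silane adds to the face anti to the butenolide (Cram-chelate), giving 4S with the C4–OH syn to C5–O.

Step 11
Reactants: 13
Product: 14, the C5 isobutyrate of 13 (C4–OH free, C2 ketone)
Conditions: i-PrCOCl (1.2 equiv), pyridine, CH2Cl2, −20 → 0 °C
Reagents that add atoms: isobutyryl chloride, CC(C)C(=O)Cl
Why: The secondary C5–OH is acylated selectively over the tertiary C4–OH; pyridine is too weak a base to trigger γ-deprotonation/elimination of the butenolide.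

Step 12
Reactants: 14
Product: 15, the (2S)-alcohol: 2,4-syn diol with C5–OiBu, C9–OTBS, terminal vinyl and sulfonylmethyl butenolide
Conditions: Et2BOMe, THF/MeOH (4:1), −78 °C; NaBH4; AcOH quench, MeOH azeotrope
Reagents that add atoms: none
Why: Narasaka–Prasad reduction: hydride attacks the boron chelate axially with the large C5 substituent equatorial, giving the 1,3-syn diol (2S); at −78 °C the butenolide and esters are not reduced.

Step 13
Reactants: 15
Product: 16, the 2,4-O-isopropylidene acetal (1,3-dioxane) of 15
Conditions: 2-methoxypropene, PPTS (cat.), CH2Cl2, 0 °C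
Reagents that add atoms: 2-methoxypropene, COC(C)=C
Why: Acetonide formation on the syn-1,3-diol masks both hydroxyls from the acyl iodide in step 15.

Step 14
Reactants: 16
Product: 17, the C8 aldehyde (α-silyloxy aldehyde; C9 descriptor is now S by CIP priority only)
Conditions: O3, CH2Cl2, −78 °C (Sudan III end-point); PPh3
Reagents that add atoms: ozone, [O-][O+]=O
Why: Ozonolysis is selective for the electron-rich vinyl group over the electron-poor conjugated butenolide alkene.

Step 15
Reactants: 17
Product: 19, (9S)-9-deoxo-9-(tert-butyldimethylsilyloxy)-2,4-O-isopropylidene derivative of the target (10-membered ring, trans-fused α-methylene lactone; 7R, 8S), via 18, the α-iodoalkyl isobutyrate of 17 (C8 epimers, not isolated)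
Conditions: i-PrCOI (1.1 equiv, from i-PrCOCl/NaI), CH2Cl2, 0 °C, 15 min → 18; then dilute to 1 mM in degassed PhCF3, Mn2(CO)10 (0.5 equiv), blue LEDs, 40 °C
Reagents that add atoms: isobutyryl iodide, CC(C)C(=O)I
Why: Proposed new method: the aldehyde is converted to an α-iodoalkyl isobutyrate (ketyl-radical surrogate, installing the C8 ester), Mn(CO)5• abstracts iodine to give a nucleophilic C8 radical kept alive by reversible iodine transfer, which adds 10-exo to butenolide C7 anti to the C6 substituent (trans lactone, 7R) and then loses EtSO2• by β-scission to unveil the exocyclic methylene; C8 is expected to be set by relay from the 9S silyloxy centre (C9–H eclipsing C8–O, attack anti to the C9–OTBS bond with the C10 tether on the reacting face, giving 8S); closest known reactions are radical allylation with allyl ethyl sulfones, Mn2(CO)10/visible-light reactions of α-acyloxy iodides, trans-selective radical additions to γ-substituted butenolides, and radical macrocyclizations.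

Step 16
Reactants: 19
Product: 20, (9S)-9-deoxo-9-hydroxy-2,4-O-isopropylidene derivative of the target
Conditions: HF·pyridine, THF/pyridine, 0 °C → rt
Reagents that add atoms: none
Why: Buffered fluoride desilylation leaves the acetonide, esters and α-methylene lactone intact; acidic rather than basic conditions avoid C8→C9 acyl migration.

Step 17
Reactants: 20
Product: 21, 2,4-O-isopropylidene derivative of the target (C9 ketone)
Conditions: Dess–Martin periodinane, NaHCO3, CH2Cl2, 0 °C → rt
Reagents that add atoms: none
Why: Mild oxidation of the only free hydroxyl gives the C9 ketone and removes the temporary stereocentre without epimerising C8 or C10.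

Step 18
Reactants: 21
Product: 22, the target
Conditions: AcOH/H2O (4:1), 40 °C
Reagents that add atoms: none
Why: Mild acid hydrolysis of the acetonide frees the C2 and C4 hydroxyls; the isobutyrates, α-acyloxy ketone and α-methylene lactone tolerate these conditions.

**Compound list**
1 | (S)-4-methyldihydrofuran-2(3H)-one | C[C@@H]1COC(=O)C1 | starting material
2 | (S)-5-hydroxy-4-methylpentan-2-one | CC(=O)C[C@H](C)CO | intermediate
3 | (S)-2-methyl-4-oxopentanal | CC(=O)C[C@H](C)C=O | intermediate
4 | (4S,5R)-5-hydroxy-4-methylhept-6-en-2-one | CC(=O)C[C@H](C)[C@H](O)C=C | intermediate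
5 | (4S,5R)-5-(TBS-oxy)-4-methylhept-6-en-2-one | CC(=O)C[C@H](C)[C@H](O[Si](C)(C)C(C)(C)C)C=C | intermediate
6 | (3R,4S)-3-(TBS-oxy)-4-methyl-6-(TMS-oxy)hepta-1,6-diene | C=C(O[Si](C)(C)C)C[C@H](C)[C@H](O[Si](C)(C)C(C)(C)C)C=C | intermediate
7 | α-methylene-γ-butyrolactone (tulipalin A) | C=C1CCOC1=O | starting material
8 | 3-(bromomethyl)furan-2(5H)-one | BrCC1=CCOC1=O | intermediate
9 | 3-[(ethylsulfonyl)methyl]furan-2(5H)-one | CCS(=O)(=O)CC1=CCOC1=O | intermediate
10 | 3-[(ethylsulfonyl)methyl]-2-(trimethylsilyloxy)furan | CCS(=O)(=O)Cc1ccoc1O[Si](C)(C)C | intermediate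
11 | methylglyoxal (2-oxopropanal) | CC(=O)C=O | starting material
12 | (R)-3-[(ethylsulfonyl)methyl]-5-[(S)-1-hydroxy-2-oxopropyl]furan-2(5H)-one | O=C1O[C@H](C=C1CS(=O)(=O)CC)[C@H](O)C(C)=O | intermediate
13 | aldol adduct (C4–OH, C5–OH, C2 ketone; 4S,5S,6R,9R,10S) | C=C[C@@H](O[Si](C)(C)C(C)(C)C)[C@@H](C)CC(=O)C[C@](C)(O)[C@@H](O)[C@@H]1OC(=O)C(CS(=O)(=O)CC)=C1 | intermediate
14 | C5 isobutyrate of 13 | C=C[C@@H](O[Si](C)(C)C(C)(C)C)[C@@H](C)CC(=O)C[C@](C)(O)[C@@H](OC(=O)C(C)C)[C@@H]1OC(=O)C(CS(=O)(=O)CC)=C1 | intermediate
15 | (2S)-alcohol, 2,4-syn diol | C=C[C@@H](O[Si](C)(C)C(C)(C)C)[C@@H](C)C[C@H](O)C[C@](C)(O)[C@@H](OC(=O)C(C)C)[C@@H]1OC(=O)C(CS(=O)(=O)CC)=C1 | intermediate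
16 | 2,4-O-isopropylidene acetal of 15 | C=C[C@@H](O[Si](C)(C)C(C)(C)C)[C@@H](C)C[C@H]2C[C@](C)(OC(C)(C)O2)[C@@H](OC(=O)C(C)C)[C@@H]1OC(=O)C(CS(=O)(=O)CC)=C1 | intermediate
17 | C8 aldehyde (seco-aldehyde) | O=C[C@@H](O[Si](C)(C)C(C)(C)C)[C@@H](C)C[C@H]2C[C@](C)(OC(C)(C)O2)[C@@H](OC(=O)C(C)C)[C@@H]1OC(=O)C(CS(=O)(=O)CC)=C1 | intermediate
18 | α-iodoalkyl isobutyrate of 17 (C8 epimers, in situ) | IC(OC(=O)C(C)C)[C@@H](O[Si](C)(C)C(C)(C)C)[C@@H](C)C[C@H]2C[C@](C)(OC(C)(C)O2)[C@@H](OC(=O)C(C)C)[C@@H]1OC(=O)C(CS(=O)(=O)CC)=C1 | intermediate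
19 | (9S)-9-deoxo-9-(TBS-oxy)-2,4-O-isopropylidene derivative of the target | C=C1C(=O)O[C@@H]2[C@@H]1[C@H](OC(=O)C(C)C)[C@@H](O[Si](C)(C)C(C)(C)C)[C@@H](C)C[C@H]3C[C@](C)(OC(C)(C)O3)[C@H]2OC(=O)C(C)C | intermediate
20 | (9S)-9-deoxo-9-hydroxy-2,4-O-isopropylidene derivative of the target | C=C1C(=O)O[C@@H]2[C@@H]1[C@H](OC(=O)C(C)C)[C@@H](O)[C@@H](C)C[C@H]3C[C@](C)(OC(C)(C)O3)[C@H]2OC(=O)C(C)C | intermediate
21 | 2,4-O-isopropylidene derivative of the target | C=C1C(=O)O[C@@H]2[C@@H]1[C@H](OC(=O)C(C)C)C(=O)[C@@H](C)C[C@H]3C[C@](C)(OC(C)(C)O3)[C@H]2OC(=O)C(C)C | intermediate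
22 | target | C=C1C(=O)O[C@@H]2[C@@H]1[C@H](OC(=O)C(C)C)C(=O)[C@@H](C)C[C@H](O)C[C@](C)(O)[C@H]2OC(=O)C(C)C | target

(The C9 descriptor reads R in 4–6 and 13–16 and S in 17–20 for the same spatial arrangement; only the CIP priorities change.)

**Totals**
- Total steps: 18 (East 5, West 4, union and endgame 9).
- Longest linear sequence: 14 steps (steps 1–5, then 10–18).

**Three steps most likely to fail, with fallbacks**
1. Step 15 (radical macrocyclization). Risks: slow 10-exo closure onto a β-substituted acceptor (oligomers, 1,5-H transfer from C2–H), acetonide or silyl ether attack by the acyl iodide, and wrong C7/C8 configuration. Fallback: reverse the order of events. Form C7–C8 first by the same radical addition–fragmentation run intermolecularly (α-iodoalkyl isobutyrate from ozonised 5 plus a C5-protected derivative of 12), then close the ring at C3–C4 by an intramolecular chelation-controlled Mukaiyama aldol. If only C8 is wrong, use the C9 epimer from plain vinylMgBr (Felkin) addition in step 3 as the relay element.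
2. Step 10 (aldol to a ketone beside a butenolide). Risks: Mukaiyama–Michael/SN2′ attack on the butenolide, retro-aldol, poor chelation control at C4. Fallback: change the nucleophile class. Use indium-mediated Barbier allylation of 12 in aqueous THF with an East-derived 2-(bromomethyl)alkene (chelation through the free C5–OH), then ozonolyse the 1,1-disubstituted alkene to the same β-hydroxy ketone.
3. Step 9 (asymmetric vinylogous aldol with methylglyoxal). Risks: handling of anhydrous methylglyoxal, and threo/enantioselectivity with this substituted silyloxyfuran. Fallback: run the racemic BF3·OEt2-mediated (threo-selective) reaction and resolve the secondary alcohol by lipase-catalysed acylation, replacing catalyst control with kinetic resolution.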